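The phenyl ring on C3 of the propanoic acid chain, the only ring of the target without a heteroatom, is disconnected into a C3-bound ethynyl group and two molecules of acetylene. One cobalt-mediated [2+2+2] cyclotrimerisation makes the three C–C bonds and the complete benzene ring at once and leaves the C3 stereocentre untouched. Its precursor is methyl (3R)-3-[4-(benzyloxy)-2,6-dimethoxyphenyl]pent-4-ynoate: the future flavone ring A is still a C2-symmetric protected phloroglucinol, and C3 carries a slim alkyne beside this bulky, electron-rich aryl group. That contrast lets a stereoconvergent copper-catalysed propargylic alkylation set C3 beforehand.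

Key step: step 5

Assumption: in step 3 the Ph-pybox antipode is the one that directs malonate to the face giving (R) at C3; this sense cannot be predicted with confidence here and has to be fixed in a first run by chiral HPLC and correlation, the other antipode being used if needed.

Remark: C3 is (R) in the target (CIP order ring A > phenyl > CH2CO2H > H); the order ring A > ethynyl > CH2 is the same, so the descriptor stays (R) from 9 to 20.

Step 1
Reactants: 1 4-hydroxy-2,6-dimethoxybenzaldehyde; 2 benzyl bromide
Product: 3 4-(benzyloxy)-2,6-dimethoxybenzaldehyde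
Conditions: BnBr (1.1 equiv), K2CO3, DMF, rt
Reagents that add atoms: benzyl bromide, BrCc1ccccc1
Why: Williamson ether synthesis: carbonate deprotonates the single phenol (acidified by the para formyl group) and the phenoxide displaces bromide from benzyl bromide by SN2, the molecule offering no other nucleophilic site.

Step 2
Reactants: 3 4-(benzyloxy)-2,6-dimethoxybenzaldehyde; 4 ethynylmagnesium bromide; 5 acetic anhydride
Product: 7 rac-1-[4-(benzyloxy)-2,6-dimethoxyphenyl]prop-2-yn-1-yl acetate, via bromomagnesium propargylic alkoxide 6 (not isolated)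
Conditions: HC≡CMgBr (1.3 equiv), THF, 0 °C; then Ac2O (3 equiv), 0 °C → rt; aq. NaHCO3, quick filtration through Et3N-deactivated silica
Reagents that add atoms: ethynylmagnesium bromide, C#C[Mg]Br; acetic anhydride, CC(=O)OC(C)=O
Why: Grignard 1,2-addition of the alkynyl nucleophile to the aldehyde followed by in-flask O-acetylation of the magnesium alkoxide, so that the acid-labile, electron-rich propargylic alcohol is never isolated; the new carbinol centre is deliberately racemic because step 3 is stereoconvergent.

Step 3
Reactants: 7 rac-1-[4-(benzyloxy)-2,6-dimethoxyphenyl]prop-2-yn-1-yl acetate; 8 dimethyl malonate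
Product: 9 dimethyl 2-[(1R)-1-[4-(benzyloxy)-2,6-dimethoxyphenyl]prop-2-yn-1-yl]propanedioate
Conditions: Cu(MeCN)4PF6 (5 mol%), Ph-pybox (6 mol%, antipode as assumed), CH2(CO2Me)2 (2 equiv), i-Pr2NEt (1.5 equiv), MeOH, −20 °C, Ar
Reagents that add atoms: dimethyl malonate, COC(=O)CC(=O)OC
Why: Copper-catalysed asymmetric propargylic alkylation: the copper acetylide of either enantiomer of 7 loses acetate to one planar copper allenylidene, and the C2-symmetric pybox ligand on copper steers the malonate to one face of its γ-carbon, which sets C3 as (R) under ligand control.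

Step 4
Reactants: 9 dimethyl 2-[(1R)-1-[4-(benzyloxy)-2,6-dimethoxyphenyl]prop-2-yn-1-yl]propanedioate
Product: 10 methyl (3R)-3-[4-(benzyloxy)-2,6-dimethoxyphenyl]pent-4-ynoate
Conditions: LiCl (3 equiv), H2O (2 equiv), DMSO, 140 °C
Reagents that add atoms: none
Why: Krapcho dealkoxycarbonylation: chloride removes one ester methyl group by SN2, the carboxylate loses CO2 and water protonates the resulting ester enolate, all under near-neutral conditions in which C3, which bears no acidic hydrogen and no leaving group, keeps its configuration.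

Step 5
Reactants: 10 methyl (3R)-3-[4-(benzyloxy)-2,6-dimethoxyphenyl]pent-4-ynoate; 11 acetylene (two molecules incorporated)
Product: 12 methyl (3R)-3-[4-(benzyloxy)-2,6-dimethoxyphenyl]-3-phenylpropanoate
Conditions: CpCo(CO)2 (20 mol%), HC≡CH (1 atm, purified, continuous stream), toluene, hν (visible), 100 °C, 10 added by syringe pump
Reagents that add atoms: acetylene, C#C
Why: Loss of CO from CpCo(CO)2 frees a CpCo fragment that binds two alkynes and couples them oxidatively to a cobaltacyclopentadiene; the third alkyne then inserts and reductive elimination releases the arene and returns Co(I). The closest known reaction type is the cobalt-catalysed [2+2+2] alkyne cyclotrimerisation (Reppe type) run as a cross-trimerisation with acetylene gas, the all-carbon counterpart of the cobalt-catalysed pyridine synthesis from a nitrile and two acetylenes. The benzene ring is closed intermolecularly from three two-carbon units on the metal template, with three C–C σ-bonds formed and the last one made by reductive elimination from the seven-membered cobaltacycle. No stereocentre is created: C3 only changes its substituent from ethynyl to phenyl, no bond to C3 is made or broken, and the neutral, aprotic, base-free medium leaves the propargylic C3–H alone, so (R) is carried over. The selectivity needed is chemoselectivity for the 1:2 cross-trimer over homo- and 2:1 trimers of 10, secured by saturating acetylene, slow addition of 10 and the crowding of the alkyne by the tertiary C3 with its 2,6-dimethoxyaryl group; regiochemistry is no issue because every 1:2 combination gives the same monosubstituted benzene, and the side product from acetylene alone is volatile benzene.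

Step 6
Reactants: 12 methyl (3R)-3-[4-(benzyloxy)-2,6-dimethoxyphenyl]-3-phenylpropanoate
Product: 13 methyl (3R)-3-(4-hydroxy-2,6-dimethoxyphenyl)-3-phenylpropanoate
Conditions: H2 (1 atm), 10% Pd/C, EtOAc–MeOH, rt
Reagents that add atoms: none
Why: Palladium-catalysed hydrogenolysis of the benzylic C–O bond of the aryl benzyl ether, placed after step 5 because the alkyne would not have survived it; the methyl ethers, the ester and the C3–aryl bonds are inert at 1 atm of hydrogen.

Step 7
Reactants: 13 methyl (3R)-3-(4-hydroxy-2,6-dimethoxyphenyl)-3-phenylpropanoate; 5 acetic anhydride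
Product: 15 methyl (3R)-3-(3-acetyl-4-hydroxy-2,6-dimethoxyphenyl)-3-phenylpropanoate, via aryl acetate 14 (not isolated)
Conditions: Ac2O (2 equiv), BF3·OEt2 (3 equiv), 0 → 70 °C; then aq. NaOAc, MeOH, 50 °C
Reagents that add atoms: acetic anhydride, CC(=O)OC(C)=O
Why: One-pot O-acetylation and BF3-mediated Fries rearrangement (Friedel–Crafts C-acylation): the acetyl group can only enter ortho to the free hydroxyl, and the two such carbons are interchanged by rotation about the aryl–C3 bond and give the same ketone, while BF3, unlike AlCl3 or BCl3, should leave intact the neighbouring methyl ether that later blocks the wrong ring closure.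

Step 8
Reactants: 15 methyl (3R)-3-(3-acetyl-4-hydroxy-2,6-dimethoxyphenyl)-3-phenylpropanoate; 16 4-methoxybenzaldehyde
Product: 18 (3R)-3-{4-hydroxy-2,6-dimethoxy-3-[(2E)-3-(4-methoxyphenyl)prop-2-enoyl]phenyl}-3-phenylpropanoic acid, via saponified keto acid 17 (not isolated)
Conditions: 4-MeOC6H4CHO (1.5 equiv), KOH (15 equiv), EtOH–H2O, rt, 48 h; then 1 M HCl, 0 °C, pH 3
Reagents that add atoms: 4-methoxybenzaldehyde, COc1ccc(C=O)cc1; potassium hydroxide, [K+].[OH-]
Why: Claisen–Schmidt condensation (crossed aldol addition of the methyl ketone enolate to the non-enolisable aldehyde, then E1cB dehydration to the conjugated (E)-enone); the excess aqueous hydroxide first saponifies the methyl ester, which is welcome because the target is the free acid, and C3 has no hydrogen that this base can remove.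

Step 9
Reactants: 18 (3R)-3-{4-hydroxy-2,6-dimethoxy-3-[(2E)-3-(4-methoxyphenyl)prop-2-enoyl]phenyl}-3-phenylpropanoic acid
Product: 19 (3R)-3-[5,7-dimethoxy-2-(4-methoxyphenyl)-4-oxo-4H-chromen-6-yl]-3-phenylpropanoic acid
Conditions: I2 (10 mol%), DMSO, 130 °C; aq. Na2S2O3
Reagents that add atoms: none
Why: Iodine-catalysed oxidative cyclisation of a 2'-hydroxychalcone to a flavone (oxa-Michael addition of the only free phenol, α-iodination and loss of HI, with DMSO reoxidising HI to I2); since the other ortho oxygen is a methyl ether, the pyranone can close only through the oxygen para to C3, which places the side chain at C6 and not at C8.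

Step 10
Reactants: 19 (3R)-3-[5,7-dimethoxy-2-(4-methoxyphenyl)-4-oxo-4H-chromen-6-yl]-3-phenylpropanoic acid
Product: 20 (3R)-3-[5,7-dihydroxy-2-(4-hydroxyphenyl)-4-oxo-4H-chromen-6-yl]-3-phenylpropanoic acid
Conditions: BBr3 (10 equiv), CH2Cl2, −78 °C → rt; H2O; 1 M NaOH (Ar), 0 °C → rt, 30 min; 1 M HCl to pH 3, 0 °C
Reagents that add atoms: none
Why: Lewis-acid cleavage of the three aryl methyl ethers (BBr3 adds to each ether oxygen, that at C5 helped by chelation to the C4 carbonyl, and bromide removes the methyl group by SN2, so no bond to C3 is involved); the brief alkaline work-up hydrolyses the aryl borates and reopens any aryl lactone formed between the acid and a flanking phenol before mild acidification releases the hydroxy acid.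

Compound list
1 | 4-hydroxy-2,6-dimethoxybenzaldehyde | O=Cc1c(OC)cc(O)cc1OC | starting material
2 | benzyl bromide | BrCc1ccccc1 | starting material
3 | 4-(benzyloxy)-2,6-dimethoxybenzaldehyde | O=Cc1c(OC)cc(OCc2ccccc2)cc1OC | intermediate
4 | ethynylmagnesium bromide | C#C[Mg]Br | starting material
5 | acetic anhydride | CC(=O)OC(C)=O | starting material
6 | bromomagnesium rac-1-[4-(benzyloxy)-2,6-dimethoxyphenyl]prop-2-yn-1-olate | C#CC(O[Mg]Br)c1c(OC)cc(OCc2ccccc2)cc1OC | intermediate
7 | rac-1-[4-(benzyloxy)-2,6-dimethoxyphenyl]prop-2-yn-1-yl acetate | CC(=O)OC(C#C)c1c(OC)cc(OCc2ccccc2)cc1OC | intermediate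
8 | dimethyl malonate | COC(=O)CC(=O)OC | starting material
9 | dimethyl 2-[(1R)-1-[4-(benzyloxy)-2,6-dimethoxyphenyl]prop-2-yn-1-yl]propanedioate | COC(=O)C(C(=O)OC)[C@H](C#C)c1c(OC)cc(OCc2ccccc2)cc1OC | intermediate
10 | methyl (3R)-3-[4-(benzyloxy)-2,6-dimethoxyphenyl]pent-4-ynoate | COC(=O)C[C@H](C#C)c1c(OC)cc(OCc2ccccc2)cc1OC | intermediate
11 | acetylene | C#C | starting material
12 | methyl (3R)-3-[4-(benzyloxy)-2,6-dimethoxyphenyl]-3-phenylpropanoate | COC(=O)C[C@H](c1ccccc1)c1c(OC)cc(OCc2ccccc2)cc1OC | intermediate
13 | methyl (3R)-3-(4-hydroxy-2,6-dimethoxyphenyl)-3-phenylpropanoate | COC(=O)C[C@H](c1ccccc1)c1c(OC)cc(O)cc1OC | intermediate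
14 | methyl (3R)-3-(4-acetoxy-2,6-dimethoxyphenyl)-3-phenylpropanoate | COC(=O)C[C@H](c1ccccc1)c1c(OC)cc(OC(C)=O)cc1OC | intermediate
15 | methyl (3R)-3-(3-acetyl-4-hydroxy-2,6-dimethoxyphenyl)-3-phenylpropanoate | COC(=O)C[C@H](c1ccccc1)c1c(OC)cc(O)c(C(C)=O)c1OC | intermediate
16 | 4-methoxybenzaldehyde | COc1ccc(C=O)cc1 | starting material
17 | (3R)-3-(3-acetyl-4-hydroxy-2,6-dimethoxyphenyl)-3-phenylpropanoic acid | OC(=O)C[C@H](c1ccccc1)c1c(OC)cc(O)c(C(C)=O)c1OC | intermediate
18 | (3R)-3-{4-hydroxy-2,6-dimethoxy-3-[(2E)-3-(4-methoxyphenyl)prop-2-enoyl]phenyl}-3-phenylpropanoic acid | OC(=O)C[C@H](c1ccccc1)c1c(OC)cc(O)c(C(=O)/C=C/c2ccc(OC)cc2)c1OC | intermediate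
19 | (3R)-3-[5,7-dimethoxy-2-(4-methoxyphenyl)-4-oxo-4H-chromen-6-yl]-3-phenylpropanoic acid | OC(=O)C[C@H](c1ccccc1)c1c(OC)cc2oc(-c3ccc(OC)cc3)cc(=O)c2c1OC | intermediate
20 | (3R)-3-[5,7-dihydroxy-2-(4-hydroxyphenyl)-4-oxo-4H-chromen-6-yl]-3-phenylpropanoic acid | O=C(O)C[C@H](c1ccccc1)c1c(O)cc2oc(-c3ccc(O)cc3)cc(=O)c2c1O | target

Total step count: 10. Longest linear sequence: 10 steps (1 to 20); the route is fully linear.

Steps most likely to fail

Step 5. The cobalt catalyst may be used up by homotrimerisation and oligomerisation of acetylene while the crowded alkyne of 10 inserts too slowly, or two molecules of 10 may end up in one arene. The fallback brings the phenyl ring in as a nucleophile instead of building it. It sets out from aldehyde 3: Horner–Wadsworth–Emmons olefination with trimethyl phosphonoacetate (NaH, THF, 0 °C → rt) should give methyl (2E)-3-[4-(benzyloxy)-2,6-dimethoxyphenyl]prop-2-enoate F1. Rhodium-catalysed asymmetric 1,4-addition of phenylboronic acid (Hayashi–Miyaura reaction; Rh(acac)(C2H4)2, BINAP antipode chosen for the (R) product, dioxane–H2O, 100 °C) then delivers 12, where the route is rejoined at step 6.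

Step 3. The very electron-rich, doubly ortho-substituted acetate may ionise outside the copper cycle (racemic substitution or methanolysis), and facial discrimination at the crowded γ-carbon may be poor, so that conversion or enantiomeric purity falls short. The fallback replaces the substitution by a conjugate addition and a resolution. It sets out from aldehyde 3: Knoevenagel condensation with Meldrum's acid (piperidine/AcOH cat., toluene, rt) should give 5-[4-(benzyloxy)-2,6-dimethoxybenzylidene]-2,2-dimethyl-1,3-dioxane-4,6-dione F2. Conjugate addition of ethynylmagnesium bromide 4 (THF, 0 °C) gives rac-5-{1-[4-(benzyloxy)-2,6-dimethoxyphenyl]prop-2-yn-1-yl}-2,2-dimethyl-1,3-dioxane-4,6-dione F3. Heating in MeOH–pyridine opens the dioxanedione and decarboxylates it to rac-methyl 3-[4-(benzyloxy)-2,6-dimethoxyphenyl]pent-4-ynoate F4. Preparative chiral SFC separates 10, where the route is rejoined at step 5, from methyl (3S)-3-[4-(benzyloxy)-2,6-dimethoxyphenyl]pent-4-ynoate F5, which is set aside.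

Step 10. Cleavage of the non-chelated 7- and 4'-methyl ethers may stay incomplete, and long exposure to BBr3/HBr may drive acid-promoted side reactions (lactone closure, opening and reclosure of the pyranone that would move the side chain to C8). The fallback unmasks in two stages, the second one basic. It sets out from 19: BCl3 (CH2Cl2, −78 → 0 °C) should remove only the chelated 5-O-methyl group to give (3R)-3-[5-hydroxy-7-methoxy-2-(4-methoxyphenyl)-4-oxo-4H-chromen-6-yl]-3-phenylpropanoic acid F6. Sodium ethanethiolate (DMF, 120 °C) then cleaves the two remaining methyl ethers by SN2 at methyl, in a medium where carboxylate and phenoxides cannot lactonise, and acidification to pH 3 gives 20.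

Further compounds
F1 | step 5 | methyl (2E)-3-[4-(benzyloxy)-2,6-dimethoxyphenyl]prop-2-enoate | COC(=O)/C=C/c1c(OC)cc(OCc2ccccc2)cc1OC
F2 | step 3 | 5-[4-(benzyloxy)-2,6-dimethoxybenzylidene]-2,2-dimethyl-1,3-dioxane-4,6-dione | CC1(C)OC(=O)C(=Cc2c(OC)cc(OCc3ccccc3)cc2OC)C(=O)O1
F3 | step 3 | rac-5-{1-[4-(benzyloxy)-2,6-dimethoxyphenyl]prop-2-yn-1-yl}-2,2-dimethyl-1,3-dioxane-4,6-dione | CC1(C)OC(=O)C(C(C#C)c2c(OC)cc(OCc3ccccc3)cc2OC)C(=O)O1
F4 | step 3 | rac-methyl 3-[4-(benzyloxy)-2,6-dimethoxyphenyl]pent-4-ynoate | COC(=O)CC(C#C)c1c(OC)cc(OCc2ccccc2)cc1OC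
F5 | step 3 | methyl (3S)-3-[4-(benzyloxy)-2,6-dimethoxyphenyl]pent-4-ynoate | COC(=O)C[C@@H](C#C)c1c(OC)cc(OCc2ccccc2)cc1OC
F6 | step 10 | (3R)-3-[5-hydroxy-7-methoxy-2-(4-methoxyphenyl)-4-oxo-4H-chromen-6-yl]-3-phenylpropanoic acid | OC(=O)C[C@H](c1ccccc1)c1c(OC)cc2oc(-c3ccc(OC)cc3)cc(=O)c2c1O
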